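**Plan**

1. Numbering: chain C1 (alkyne CH) to C15 (CH3). Ring A = O–C7–C8–C9–C10 (Z enol ether C6=C7, Br on C8). Ring B = O–C9–C10–C11–C12 (CHBr–Et arm on C12). The rings are cis-fused along C9–C10.
2. Enabling feature: the ring B oxygen on C12 and the bromine on C13 are anti across a bond that maps onto an E double bond, and O9 and C11 are cis on ring A. Ring B is therefore the retron of a bromonium-ion 5-exo etherification, the bromoperoxidase step assumed in the biogenesis of these C15 bromo ethers.
3. Retrosynthetic cuts, in order: C8–Br (from C8–OH with inversion); C6=C7 (modified Julia olefination of a lactone C7=O with a C1–C6 sulfone); O–C12 together with C13–Br (bromoetherification); C11–C12 (cuprate coupling). The lactone is an oxidation-level helper: it keeps the electron-rich enol ether out of the bromination and is converted afterwards.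
4. Forward order: ring A comes ready-made as the γ-lactone of D-gulonic acid (its C2, C3, C4 become C8, C9, C10). The (E)-pentenyl arm is attached, ring B is closed last, then the enol ether/enyne arm and the C8 bromide are installed.
5. Stereochemistry: C8–C10 from the chiral pool; C12 by exo closure of the cis-bicycle; C13 by anti addition to the E alkene; C8–Br by SN2 inversion; C3=C4 by Zn(Cu/Ag) cis-reduction; C6=C7 by allylic-strain control in the olefination.

Key step: step 7

Remark: D-gulono-1,4-lactone, but-1-yne, but-3-yn-1-ol and (bromoethynyl)triisopropylsilane are taken as commercial.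

**Route**

Step 1
Reactants: 1 D-gulono-1,4-lactone
Product: 2 2,3:5,6-di-O-isopropylidene-D-gulono-1,4-lactone
Conditions: Me2C(OMe)2, acetone, TsOH·H2O (cat.), rt
Reagents that add atoms: 2,2-dimethoxypropane, COC(C)(C)OC
Why: Acid-catalysed transacetalisation should protect the cis-2,3-diol and the terminal 5,6-diol as acetonides without touching any stereocentre.

Step 2
Reactants: 2 2,3:5,6-di-O-isopropylidene-D-gulono-1,4-lactone
Product: 4 2,3-O-isopropylidene-L-lyxono-1,4-lactone, via C5 aldehyde lactone 3 (not isolated)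
Conditions: H5IO6, EtOAc, rt; then NaBH4 (limiting), EtOH, −20 °C
Reagents that add atoms: none
Why: Periodic acid should hydrolyse the more labile terminal acetonide and cleave the freed 5,6-glycol (Malaprade cleavage), and the aldehyde should then be reduced much faster than the lactone, C4 (later C10) not being enolised under these conditions.

Step 3
Reactants: 4 2,3-O-isopropylidene-L-lyxono-1,4-lactone
Product: 5 2,3-O-isopropylidene-5-O-(trifluoromethylsulfonyl)-L-lyxono-1,4-lactone
Conditions: Tf2O, pyridine, CH2Cl2, −30 °C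
Reagents that add atoms: trifluoromethanesulfonic anhydride, O=S(=O)(OS(=O)(=O)C(F)(F)F)C(F)(F)F
Why: Sulfonylation of the only free (primary) hydroxyl should give the triflate needed for C–C coupling at C11.

Step 4
Reactants: 6 but-1-yne
Product: 8 (E)-1-iodobut-1-ene, via (E)-but-1-enylzirconocene chloride 7 (not isolated)
Conditions: Cp2Zr(H)Cl, THF, rt; then I2, 0 °C
Reagents that add atoms: iodine, II
Why: Syn hydrozirconation places zirconium on the terminal carbon and iododemetalation proceeds with retention, so the E iodide should form as a single isomer.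

Step 5
Reactants: 5 2,3-O-isopropylidene-5-O-(trifluoromethylsulfonyl)-L-lyxono-1,4-lactone; 8 (E)-1-iodobut-1-ene
Product: 11 (E)-5,6,7,8,9-pentadeoxy-2,3-O-isopropylidene-L-lyxo-non-6-enono-1,4-lactone, via (E)-but-1-enyllithium 9 (not isolated), via lithium di[(E)-but-1-enyl]cuprate 10 (not isolated)
Conditions: 8, t-BuLi (2 equiv), Et2O, −78 °C; CuI (0.5 equiv), −40 °C; then 5, −78 to −30 °C
Reagents that add atoms: none
Why: SN2 alkylation of a lithium dialkenylcuprate by the primary triflate (sp3–sp2 coupling) should form C11–C12 with retention of the alkenyl geometry, the cuprate being too unreactive toward the lactone carbonyl at low temperature.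

Step 6
Reactants: 11 (E)-5,6,7,8,9-pentadeoxy-2,3-O-isopropylidene-L-lyxo-non-6-enono-1,4-lactone
Product: 12 (E)-5,6,7,8,9-pentadeoxy-L-lyxo-non-6-enono-1,4-lactone (all-cis 2,3-dihydroxy-4-[(E)-pent-2-enyl]-γ-butyrolactone)
Conditions: TFA–H2O (9:1), 0 °C
Reagents that add atoms: none
Why: Acid hydrolysis of the lactone-fused acetonide should free the cis C8/C9 diol, the lactone and the isolated E alkene tolerating brief cold aqueous acid.

Step 7
Reactants: 12 (E)-5,6,7,8,9-pentadeoxy-L-lyxo-non-6-enono-1,4-lactone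
Product: 13 (3R,3aS,5R,6aS)-5-[(1S)-1-bromopropyl]-3-hydroxyhexahydrofuro[3,2-b]furan-2-one
Conditions: NBS (1.1 equiv), MeCN, 0 °C, dark
Reagents that add atoms: N-bromosuccinimide, O=C1CCC(=O)N1Br
Why: NBS should transfer Br+ to the (E)-C12=C13 alkene, and the bromonium ion is opened at C12 by the C9 hydroxyl with loss of a proton to succinimide anion; this copies the presumed haloperoxidase bromoetherification, and its closest known reaction type is the NBS- or TBCO-mediated 5-exo bromoetherification of γ,δ-unsaturated alcohols. Ring B (O–C9–C10–C11–C12) closes in the 5-exo mode, which should be preferred over 6-endo opening at C13 (both alkene carbons are secondary, so ring size decides) and over 6-exo attack by the C8 hydroxyl, which is less nucleophilic next to the lactone carbonyl. C12 is controlled by the ring fusion: O9 and C11 are cis on ring A, so the new ring must be cis-fused, and the CHBr–Et arm should take the exo (convex) side away from ring A, which gives 12R. C13 is controlled by the stereospecific anti addition of oxygen and bromine across the E double bond, which gives 13S once C12 is fixed. The step needs chemoselectivity, secured by keeping ring A at the lactone level so that C12=C13 is the only alkene present, and facial selectivity, secured by the exo preference of the cis-bicyclo[3.3.0] transition state.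

Step 8
Reactants: 13 (3R,3aS,5R,6aS)-5-[(1S)-1-bromopropyl]-3-hydroxyhexahydrofuro[3,2-b]furan-2-one
Product: 14 (3R,3aR,5R,6aS)-5-[(1S)-1-bromopropyl]-3-{[tert-butyl(dimethyl)silyl]oxy}hexahydrofuro[3,2-b]furan-2-one
Conditions: TBSOTf, 2,6-lutidine, CH2Cl2, −78 to 0 °C
Reagents that add atoms: tert-butyldimethylsilyl trifluoromethanesulfonate, CC(C)(C)[Si](C)(C)OS(=O)(=O)C(F)(F)F
Why: Silylation with the reactive silyl triflate should mask the concave-face C8 hydroxyl for the carbanion chemistry of step 13.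

Step 9
Reactants: 15 but-3-yn-1-ol; 16 (bromoethynyl)triisopropylsilane
Product: 17 6-(triisopropylsilyl)hexa-3,5-diyn-1-ol
Conditions: CuCl (cat.), NH2OH·HCl (cat.), n-BuNH2, H2O–CH2Cl2, 0 °C
Reagents that add atoms: none
Why: Cadiot–Chodkiewicz coupling of a terminal alkyne with a bromoalkyne should give the unsymmetrical diyne, the bulky silyl cap resisting the amine.

Step 10
Reactants: 17 6-(triisopropylsilyl)hexa-3,5-diyn-1-ol
Product: 18 (3Z)-6-(triisopropylsilyl)hex-3-en-5-yn-1-ol
Conditions: Zn(Cu/Ag), MeOH–H2O, 40 °C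
Reagents that add atoms: none
Why: Activated-zinc semi-reduction adds two hydrogens cis to the hydroxyl-assisted internal alkyne of the conjugated diyne and should leave the silyl-capped alkyne alone, which sets the 3Z alkene.

Step 11
Reactants: 18 (3Z)-6-(triisopropylsilyl)hex-3-en-5-yn-1-ol
Product: 19 2-{[(3Z)-6-(triisopropylsilyl)hex-3-en-5-yn-1-yl]sulfanyl}-1,3-benzothiazole
Conditions: 2-mercaptobenzothiazole, PPh3, DIAD, THF, 0 °C to rt
Reagents that add atoms: 1,3-benzothiazole-2-thiol, Sc1nc2ccccc2s1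
Why: Mitsunobu thioetherification of the primary alcohol with the acidic heteroaryl thiol should proceed by SN2 on the alkoxyphosphonium ion.

Step 12
Reactants: 19 2-{[(3Z)-6-(triisopropylsilyl)hex-3-en-5-yn-1-yl]sulfanyl}-1,3-benzothiazole
Product: 20 2-{[(3Z)-6-(triisopropylsilyl)hex-3-en-5-yn-1-yl]sulfonyl}-1,3-benzothiazole
Conditions: (NH4)6Mo7O24·4H2O (cat.), 30% H2O2, EtOH, 0 °C to rt
Reagents that add atoms: hydrogen peroxide, OO
Why: Molybdate-catalysed peroxide oxidation should take the sulfide to the sulfone without epoxidising the electron-poor silyl enyne.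

Step 13
Reactants: 14 (3R,3aR,5R,6aS)-5-[(1S)-1-bromopropyl]-3-{[tert-butyl(dimethyl)silyl]oxy}hexahydrofuro[3,2-b]furan-2-one; 20 2-{[(3Z)-6-(triisopropylsilyl)hex-3-en-5-yn-1-yl]sulfonyl}-1,3-benzothiazole
Product: 22 (2Z,3R,3aR,5R,6aS)-5-[(1S)-1-bromopropyl]-3-{[tert-butyl(dimethyl)silyl]oxy}-2-[(3Z)-6-(triisopropylsilyl)hex-3-en-5-yn-1-ylidene]hexahydrofuro[3,2-b]furan, via hemiketal sulfone adduct 21 (not isolated)
Conditions: 14 + 20, LiHMDS added last, THF, −78 °C; AcOH; then DBU, THF, rt
Reagents that add atoms: none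
Why: In this modified Julia olefination of a lactone the lithiated sulfone should add to the C7 carbonyl from the exo face, and the hemiketal then undergoes Smiles rearrangement and loses SO2 and benzothiazolone to give the exocyclic enol ether, the Z isomer (C5 cis to the ring oxygen) being expected to prevail because the E isomer suffers allylic strain with the C8 silyloxy group.

Step 14
Reactants: 22 (2Z,3R,3aR,5R,6aS)-5-[(1S)-1-bromopropyl]-3-{[tert-butyl(dimethyl)silyl]oxy}-2-[(3Z)-6-(triisopropylsilyl)hex-3-en-5-yn-1-ylidene]hexahydrofuro[3,2-b]furan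
Product: 23 (2Z,3R,3aS,5R,6aS)-5-[(1S)-1-bromopropyl]-2-[(3Z)-hex-3-en-5-yn-1-ylidene]hexahydrofuro[3,2-b]furan-3-ol
Conditions: TBAF (2.5 equiv), THF, 0 °C
Reagents that add atoms: none
Why: Fluoride should cleave the O–Si bond at C8 and the C–Si bond of the alkyne in one operation, conditions under which the enol ether and the secondary bromide should be stable.

Step 15
Reactants: 23 (2Z,3R,3aS,5R,6aS)-5-[(1S)-1-bromopropyl]-2-[(3Z)-hex-3-en-5-yn-1-ylidene]hexahydrofuro[3,2-b]furan-3-ol
Product: 24 (2Z,3S,3aR,5R,6aS)-3-bromo-5-[(1S)-1-bromopropyl]-2-[(3Z)-hex-3-en-5-yn-1-ylidene]hexahydrofuro[3,2-b]furan (target)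
Conditions: CBr4, PPh3, 2,6-lutidine, CH2Cl2, 0 °C
Reagents that add atoms: carbon tetrabromide, BrC(Br)(Br)Br
Why: In this Appel reaction bromide should displace the alkoxyphosphonium group at the allylic C8 by SN2 from the open exo face, so the endo C8–O bond is replaced by the exo C8–Br bond with inversion (8R alcohol to 8S bromide), the lutidine buffer protecting the enol ether from acid.

**Compound list**

1 | D-gulono-1,4-lactone | O=C1O[C@@H]([C@H](O)CO)[C@@H](O)[C@H]1O | starting material
2 | 2,3:5,6-di-O-isopropylidene-D-gulono-1,4-lactone | O=C1O[C@@H]([C@H]3COC(C)(C)O3)[C@H]2OC(C)(C)O[C@@H]12 | intermediate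
3 | 2,3-O-isopropylidene-L-lyxono-1,4-lactone C5 aldehyde (5-oxo compound) | O=C1O[C@@H](C=O)[C@H]2OC(C)(C)O[C@@H]12 | intermediate (not isolated)
4 | 2,3-O-isopropylidene-L-lyxono-1,4-lactone | O=C1O[C@@H](CO)[C@H]2OC(C)(C)O[C@@H]12 | intermediate
5 | 2,3-O-isopropylidene-5-O-(trifluoromethylsulfonyl)-L-lyxono-1,4-lactone | O=C1O[C@@H](COS(=O)(=O)C(F)(F)F)[C@H]2OC(C)(C)O[C@@H]12 | intermediate
6 | but-1-yne | CCC#C | starting material
7 | (E)-but-1-enylzirconocene chloride | CC/C=C/[Zr](Cl)(C1C=CC=C1)C1C=CC=C1 | intermediate (not isolated)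
8 | (E)-1-iodobut-1-ene | CC/C=C/I | intermediate
9 | (E)-but-1-enyllithium | CC/C=C/[Li] | intermediate (not isolated)
10 | lithium di[(E)-but-1-enyl]cuprate | CC/C=C/[Cu-]/C=C/CC.[Li+] | intermediate (not isolated)
11 | (E)-5,6,7,8,9-pentadeoxy-2,3-O-isopropylidene-L-lyxo-non-6-enono-1,4-lactone | O=C1O[C@@H](C/C=C/CC)[C@H]2OC(C)(C)O[C@@H]12 | intermediate
12 | (E)-5,6,7,8,9-pentadeoxy-L-lyxo-non-6-enono-1,4-lactone | O=C1O[C@@H](C/C=C/CC)[C@@H](O)[C@H]1O | intermediate
13 | (3R,3aS,5R,6aS)-5-[(1S)-1-bromopropyl]-3-hydroxyhexahydrofuro[3,2-b]furan-2-one (cis-fused; OH endo, bromopropyl arm exo) | O=C1O[C@H]2C[C@H]([C@@H](Br)CC)O[C@H]2[C@H]1O | intermediate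
14 | (3R,3aR,5R,6aS)-5-[(1S)-1-bromopropyl]-3-{[tert-butyl(dimethyl)silyl]oxy}hexahydrofuro[3,2-b]furan-2-one | O=C1O[C@H]2C[C@H]([C@@H](Br)CC)O[C@H]2[C@H]1O[Si](C)(C)C(C)(C)C | intermediate
15 | but-3-yn-1-ol | C#CCCO | starting material
16 | (bromoethynyl)triisopropylsilane | CC(C)[Si](C(C)C)(C(C)C)C#CBr | starting material
17 | 6-(triisopropylsilyl)hexa-3,5-diyn-1-ol | CC(C)[Si](C(C)C)(C(C)C)C#CC#CCCO | intermediate
18 | (3Z)-6-(triisopropylsilyl)hex-3-en-5-yn-1-ol | CC(C)[Si](C(C)C)(C(C)C)C#C/C=C\CCO | intermediate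
19 | 2-{[(3Z)-6-(triisopropylsilyl)hex-3-en-5-yn-1-yl]sulfanyl}-1,3-benzothiazole | CC(C)[Si](C(C)C)(C(C)C)C#C/C=C\CCSc1nc2ccccc2s1 | intermediate
20 | 2-{[(3Z)-6-(triisopropylsilyl)hex-3-en-5-yn-1-yl]sulfonyl}-1,3-benzothiazole | CC(C)[Si](C(C)C)(C(C)C)C#C/C=C\CCS(=O)(=O)c1nc2ccccc2s1 | intermediate
21 | hemiketal sulfone adduct of 14 and 20 (C6/C7 configuration undefined) | CC(C)[Si](C(C)C)(C(C)C)C#C/C=C\CC(C1(O)O[C@H]2C[C@H]([C@@H](Br)CC)O[C@H]2[C@H]1O[Si](C)(C)C(C)(C)C)S(=O)(=O)c1nc2ccccc2s1 | intermediate (not isolated)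
22 | (2Z,3R,3aR,5R,6aS)-5-[(1S)-1-bromopropyl]-3-{[tert-butyl(dimethyl)silyl]oxy}-2-[(3Z)-6-(triisopropylsilyl)hex-3-en-5-yn-1-ylidene]hexahydrofuro[3,2-b]furan | CC(C)[Si](C(C)C)(C(C)C)C#C/C=C\C/C=C1\O[C@H]2C[C@H]([C@@H](Br)CC)O[C@H]2[C@H]1O[Si](C)(C)C(C)(C)C | intermediate
23 | (2Z,3R,3aS,5R,6aS)-5-[(1S)-1-bromopropyl]-2-[(3Z)-hex-3-en-5-yn-1-ylidene]hexahydrofuro[3,2-b]furan-3-ol | C#C/C=C\C/C=C1\O[C@H]2C[C@H]([C@@H](Br)CC)O[C@H]2[C@H]1O | intermediate
24 | (2Z,3S,3aR,5R,6aS)-3-bromo-5-[(1S)-1-bromopropyl]-2-[(3Z)-hex-3-en-5-yn-1-ylidene]hexahydrofuro[3,2-b]furan | C#C/C=C\C/C=C1\O[C@H]2C[C@H]([C@@H](Br)CC)O[C@H]2[C@@H]1Br | target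

**Step count and risks**

Total step count: 15. Longest linear sequence: 10 steps (1, 2, 3, 5, 6, 7, 8, 13, 14, 15).

Most likely to fail:

Step 13. The base may enolise the lactone and expel the ring B oxygen from C9 instead of adding to the carbonyl, or the sulfinate elimination may give poor Z/E control. The fallback sets out from 14 and 18 and comes back at 22, using a titanium alkylidene in place of the sulfone carbanion (Takai–Utimoto alkylidenation, which is Z-selective for ester carbonyls). Enynol 18 would be oxidised with buffered periodinane (DMP, NaHCO3) to (3Z)-6-(triisopropylsilyl)hex-3-en-5-ynal F1, used at once. F1 would be converted with triphenyl phosphite–bromine into [(3Z)-6,6-dibromohex-3-en-1-yn-1-yl]triisopropylsilane F2. F2 with Zn, TiCl4, TMEDA and catalytic PbCl2 in THF should then alkylidenate lactone 14 to 22.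

Step 15. Bromide may attack C6 with allylic transposition (SN2′), or acid formed in the phosphonium chemistry may degrade the enol ether. The fallback sets out from 23 and comes back at 24 and separates activation from displacement. The alcohol would be converted with MsCl and Et3N at −40 °C into the C8 methanesulfonate F3, and the cold solution treated with anhydrous LiBr in THF. Substitution should then occur by plain SN2 with a bromide salt, without a phosphonium intermediate and without HBr.

Step 7. Closure may occur on the wrong alkene face (endo arm at C12), or the C8 hydroxyl may compete by 6-exo attack. The fallback sets out from 12 and comes back at 14 and replaces the bromonium closure by a stereospecific syn oxidative cyclisation followed by substitution. Diol 12 would be silylated selectively at the more acidic, less hindered C8 hydroxyl (TBSCl, imidazole, DMF, −20 °C) to (E)-2-O-[tert-butyl(dimethyl)silyl]-5,6,7,8,9-pentadeoxy-L-lyxo-non-6-enono-1,4-lactone F4. Rhenium(VII) oxidative cyclisation (Re2O7, 2,6-lutidine, CH2Cl2) should add O9 and a new hydroxyl syn across the E alkene with trans-THF selectivity, giving (3R,3aR,5R,6aS)-3-{[tert-butyl(dimethyl)silyl]oxy}-5-[(1R)-1-hydroxypropyl]hexahydrofuro[3,2-b]furan-2-one F5. An Appel reaction (CBr4, PPh3) would then invert C13 to give 14.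

**Further compounds**

F1 | step 13 | (3Z)-6-(triisopropylsilyl)hex-3-en-5-ynal | CC(C)[Si](C(C)C)(C(C)C)C#C/C=C\CC=O
F2 | step 13 | [(3Z)-6,6-dibromohex-3-en-1-yn-1-yl]triisopropylsilane | CC(C)[Si](C(C)C)(C(C)C)C#C/C=C\CC(Br)Br
F3 | step 15 | (2Z,3R,3aR,5R,6aS)-5-[(1S)-1-bromopropyl]-2-[(3Z)-hex-3-en-5-yn-1-ylidene]hexahydrofuro[3,2-b]furan-3-yl methanesulfonate | C#C/C=C\C/C=C1\O[C@H]2C[C@H]([C@@H](Br)CC)O[C@H]2[C@H]1OS(C)(=O)=O
F4 | step 7 | (E)-2-O-[tert-butyl(dimethyl)silyl]-5,6,7,8,9-pentadeoxy-L-lyxo-non-6-enono-1,4-lactone | O=C1O[C@@H](C/C=C/CC)[C@@H](O)[C@H]1O[Si](C)(C)C(C)(C)C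
F5 | step 7 | (3R,3aR,5R,6aS)-3-{[tert-butyl(dimethyl)silyl]oxy}-5-[(1R)-1-hydroxypropyl]hexahydrofuro[3,2-b]furan-2-one | O=C1O[C@H]2C[C@H]([C@H](O)CC)O[C@H]2[C@H]1O[Si](C)(C)C(C)(C)C
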